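**Retrosynthetic overview**

1. Numbering (germacrane): C6 lactone O–CH, C7 ring-fusion CH, C8 acyloxy CH, C9 acetoxy CH, C10 C–CO2Me, C11=C13 exocyclic methylene, C12 lactone C=O.
2. Enabling feature: C7, shared by the ten-membered ring and the γ-lactone, is allylic to the exocyclic C11=C13 methylene and carries the carbinol C8 (a homoallylic alcohol retron). C7–C8 is cut to a C8 aldehyde and a ring-locked 3-(bromomethyl)butenolide (C13–Br), so that C6 relays to C7 and C8 while the carbocycle closes and the α-methylene lactone appears.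
3. The C8 ester is attached last by Mitsunobu inversion, because the allylation is predicted to give the 8α-alcohol; C9 is bought (glycidol), C6 is set by Sharpless kinetic resolution.
4. Open-chain precursor: C1=C10 enoate by aldol/E1cB between a geranyl-acetate-derived aldehyde (C1–C6, C4=C5 E) and a β-silyloxy ester (C8–C10, C14); butenolide by ring-closing metathesis of a 2-(bromomethyl)acrylate.
5. Ring order: five-membered butenolide first (step 14), ten-membered carbocycle second (step 17).

Key step: step 17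

Remark: atom labels C1–C15 in the text follow germacrane numbering of the target; locants inside compound names are those of the named chain. The C1=C10 bond is read as drawn (CO2Me trans to C2, ring carbons C2 and C9 cis).

**Route**

Step 1
Reactants: 1 (R)-glycidol
Product: 2 (S)-2-[(4-methoxybenzyloxy)methyl]oxirane
Conditions: NaH, 4-methoxybenzyl chloride, Bu4NI (cat.), THF/DMF, 0 °C → rt
Reagents that add atoms: 4-methoxybenzyl chloride COc1ccc(CCl)cc1
Why: Williamson etherification of the primary alkoxide leaves the epoxide stereocentre untouched (the Payne rearrangement of glycidol is degenerate), the descriptor changing from R to S only through the priority change.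

Step 2
Reactants: 2 (S)-2-[(4-methoxybenzyloxy)methyl]oxirane
Product: 3 methyl (S)-3-hydroxy-4-(4-methoxybenzyloxy)butanoate
Conditions: Co2(CO)8 (5 mol%), 3-hydroxypyridine (10 mol%), CO (40 bar), MeOH/THF, 60 °C
Reagents that add atoms: carbon monoxide [C-]#[O+]; methanol CO
Why: Cobalt-catalysed ring-opening methoxycarbonylation of a terminal epoxide, in which the cobalt carbonyl anion attacks the unsubstituted carbon, so the future C9 keeps its configuration and the C14–C10–C9–C8 unit is obtained directly.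

Step 3
Reactants: 3 methyl (S)-3-hydroxy-4-(4-methoxybenzyloxy)butanoate
Product: 4 methyl (S)-3-(tert-butyldimethylsilyloxy)-4-(4-methoxybenzyloxy)butanoate
Conditions: TBSCl, imidazole, DMF, rt
Reagents that add atoms: tert-butyldimethylsilyl chloride CC(C)(C)[Si](C)(C)Cl
Why: Standard silylation gives a base-stable O9 protecting group that tolerates ester enolate formation in step 5.

Step 4
Reactants: 5 geranyl acetate
Product: 6 (E)-3-methyl-6-oxohex-2-en-1-yl acetate
Conditions: O3 (1 equiv), CH2Cl2, −78 °C; then Me2S, −78 °C → rt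
Reagents that add atoms: ozone [O-][O+]=O
Why: Chemoselective ozonolysis of the remote, more electron-rich trisubstituted alkene (the alkene next to the allylic acetate is deactivated) gives the C1–C6 unit with the E C4=C5 bond and the C4 methyl group in place.

Step 5
Reactants: 4 methyl (S)-3-(tert-butyldimethylsilyloxy)-4-(4-methoxybenzyloxy)butanoate; 6 (E)-3-methyl-6-oxohex-2-en-1-yl acetate
Product: 7 methyl (6E)-8-acetoxy-2-[(1S)-1-(tert-butyldimethylsilyloxy)-2-(4-methoxybenzyloxy)ethyl]-3-hydroxy-6-methyloct-6-enoate (mixture at C2 and C3)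
Conditions: LiN(iPr)2, THF, −78 °C; then 6, −78 °C; sat. NH4Cl
Reagents that add atoms: none
Why: Lithium ester enolate aldol addition, in which at −78 °C addition to the aldehyde outruns β-elimination of the silyloxy group and attack on the acetate; the two new stereocentres are erased in step 6.

Step 6
Reactants: 7 methyl (6E)-8-acetoxy-2-[(1S)-1-(tert-butyldimethylsilyloxy)-2-(4-methoxybenzyloxy)ethyl]-3-hydroxy-6-methyloct-6-enoate
Product: 9 methyl (2E,6E)-8-acetoxy-2-[(1S)-1-(tert-butyldimethylsilyloxy)-2-(4-methoxybenzyloxy)ethyl]-6-methylocta-2,6-dienoate, via mesylate 8 (not isolated)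
Conditions: MsCl, Et3N, CH2Cl2, 0 °C; then DBU, 0 °C → rt
Reagents that add atoms: none
Why: Mesylation and E1cB elimination through the ester enolate should give the thermodynamically preferred tiglate-type E enoate (C2 trans to CO2Me, cis to C9), the mesylate leaving far more readily than the silyloxy group.

Step 7
Reactants: 9 methyl (2E,6E)-8-acetoxy-2-[(1S)-1-(tert-butyldimethylsilyloxy)-2-(4-methoxybenzyloxy)ethyl]-6-methylocta-2,6-dienoate
Product: 10 methyl (2E,6E)-2-[(1S)-1-(tert-butyldimethylsilyloxy)-2-(4-methoxybenzyloxy)ethyl]-8-hydroxy-6-methylocta-2,6-dienoate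
Conditions: K2CO3 (0.2 equiv), MeOH, 0 °C
Reagents that add atoms: none
Why: Base-catalysed methanolysis removes the primary allylic acetate, while the methyl ester exchanges degenerately and the silyl ether, the PMB ether and the enoate are stable.

Step 8
Reactants: 10 methyl (2E,6E)-2-[(1S)-1-(tert-butyldimethylsilyloxy)-2-(4-methoxybenzyloxy)ethyl]-8-hydroxy-6-methylocta-2,6-dienoate
Product: 11 methyl (2E,6E)-2-[(1S)-1-(tert-butyldimethylsilyloxy)-2-(4-methoxybenzyloxy)ethyl]-6-methyl-8-oxoocta-2,6-dienoate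
Conditions: MnO2, CH2Cl2, rt
Reagents that add atoms: none
Why: Allylic oxidation with MnO2 touches only the allylic alcohol and does not isomerise the E trisubstituted alkene.

Step 9
Reactants: 11 methyl (2E,6E)-2-[(1S)-1-(tert-butyldimethylsilyloxy)-2-(4-methoxybenzyloxy)ethyl]-6-methyl-8-oxoocta-2,6-dienoate
Product: 12 methyl (2E,6E)-2-[(1S)-1-hydroxy-2-(4-methoxybenzyloxy)ethyl]-6-methyl-8-oxoocta-2,6-dienoate
Conditions: HF·pyridine, pyridine/THF, 0 °C → rt
Reagents that add atoms: none
Why: Buffered fluoride desilylation spares the PMB ether, the enal and the enoate, and the liberated β-hydroxyl cannot lactonise onto the C14 ester.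

Step 10
Reactants: 12 methyl (2E,6E)-2-[(1S)-1-hydroxy-2-(4-methoxybenzyloxy)ethyl]-6-methyl-8-oxoocta-2,6-dienoate
Product: 13 methyl (2E,6E)-2-[(1S)-1-acetoxy-2-(4-methoxybenzyloxy)ethyl]-6-methyl-8-oxoocta-2,6-dienoate
Conditions: Ac2O, pyridine, DMAP (cat.), CH2Cl2, 0 °C
Reagents that add atoms: acetic anhydride CC(=O)OC(C)=O
Why: Standard acetylation installs the C9 acetate of the target at this point because no strongly basic step follows.

Step 11
Reactants: 13 methyl (2E,6E)-2-[(1S)-1-acetoxy-2-(4-methoxybenzyloxy)ethyl]-6-methyl-8-oxoocta-2,6-dienoate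
Product: 14 methyl (2E,6E)-2-[(1S)-1-acetoxy-2-(4-methoxybenzyloxy)ethyl]-8-hydroxy-6-methyldeca-2,6,9-trienoate (both C8 epimers)
Conditions: CH2=CHMgBr, THF, −78 °C; sat. NH4Cl
Reagents that add atoms: vinylmagnesium bromide C=C[Mg]Br
Why: 1,2-Addition of the vinyl Grignard reagent to the aldehyde is much faster at −78 °C than attack on the acetate or the methyl enoate; no stereocontrol is expected and the C6 epimers are separated chemically in step 12.

Step 12
Reactants: 14 methyl (2E,6E)-2-[(1S)-1-acetoxy-2-(4-methoxybenzyloxy)ethyl]-8-hydroxy-6-methyldeca-2,6,9-trienoate (both C8 epimers)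
Product: 15 methyl (2E,6E,8S)-2-[(1S)-1-acetoxy-2-(4-methoxybenzyloxy)ethyl]-8-hydroxy-6-methyldeca-2,6,9-trienoate
Conditions: Ti(OiPr)4 (0.3 equiv), D-(−)-diisopropyl tartrate (0.36 equiv), tBuOOH (0.6 equiv), 4 Å MS, CH2Cl2, −20 °C
Reagents that add atoms: none
Why: Sharpless kinetic resolution under reagent control: with the D-(−)-tartrate the (6R) epimer should be epoxidised quickly at its C4=C5 bond, whereas the wanted (6S) epimer is mismatched there, carries only a far less reactive vinyl group as the alternative, and should be recovered.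

Step 13
Reactants: 15 methyl (2E,6E,8S)-2-[(1S)-1-acetoxy-2-(4-methoxybenzyloxy)ethyl]-8-hydroxy-6-methyldeca-2,6,9-trienoate; 16 2-(bromomethyl)acrylic acid
Product: 17 methyl (2E,6E,8S)-2-[(1S)-1-acetoxy-2-(4-methoxybenzyloxy)ethyl]-8-[2-(bromomethyl)acryloyloxy]-6-methyldeca-2,6,9-trienoate
Conditions: N,N'-dicyclohexylcarbodiimide, DMAP (10 mol%), CH2Cl2, −20 → 0 °C
Reagents that add atoms: none
Why: Steglich esterification proceeds with retention at C6, and low temperature with only catalytic DMAP limits SN2′ attack of the amine on the allylic bromide.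

Step 14
Reactants: 17 methyl (2E,6E,8S)-2-[(1S)-1-acetoxy-2-(4-methoxybenzyloxy)ethyl]-8-[2-(bromomethyl)acryloyloxy]-6-methyldeca-2,6,9-trienoate
Product: 18 methyl (2E,6E)-2-[(1S)-1-acetoxy-2-(4-methoxybenzyloxy)ethyl]-7-[(2R)-4-(bromomethyl)-5-oxo-2,5-dihydrofuran-2-yl]-6-methylhepta-2,6-dienoate
Conditions: second-generation Hoveyda–Grubbs catalyst (10 mol%), 1,4-benzoquinone (20 mol%), toluene (5 mM), 70 °C
Reagents that add atoms: none
Why: Ring-closing metathesis between the vinyl group and the 1,1-disubstituted acrylate closes the butenolide with loss of ethylene, the trisubstituted C4=C5 and C1=C10 alkenes being too hindered to compete and the C13 bromide staying in place.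

Step 15
Reactants: 18 methyl (2E,6E)-2-[(1S)-1-acetoxy-2-(4-methoxybenzyloxy)ethyl]-7-[(2R)-4-(bromomethyl)-5-oxo-2,5-dihydrofuran-2-yl]-6-methylhepta-2,6-dienoate
Product: 19 methyl (2E,6E)-2-[(1S)-1-acetoxy-2-hydroxyethyl]-7-[(2R)-4-(bromomethyl)-5-oxo-2,5-dihydrofuran-2-yl]-6-methylhepta-2,6-dienoate
Conditions: DDQ, CH2Cl2/pH 7 buffer, 0 °C
Reagents that add atoms: none
Why: Oxidative PMB cleavage under neutral conditions is compatible with the allylic bromide, the acetate and the base-sensitive butenolide; the alcohol is taken on at once so that neither acetyl migration nor lactonisation onto the C14 ester can set in.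

Step 16
Reactants: 19 methyl (2E,6E)-2-[(1S)-1-acetoxy-2-hydroxyethyl]-7-[(2R)-4-(bromomethyl)-5-oxo-2,5-dihydrofuran-2-yl]-6-methylhepta-2,6-dienoate
Product: 20 methyl (2E,6E)-2-[(1S)-1-acetoxy-2-oxoethyl]-7-[(2R)-4-(bromomethyl)-5-oxo-2,5-dihydrofuran-2-yl]-6-methylhepta-2,6-dienoate
Conditions: Dess–Martin periodinane, NaHCO3, CH2Cl2, 0 °C → rt
Reagents that add atoms: none
Why: Dess–Martin oxidation under buffered, non-basic conditions should give the α-acetoxy aldehyde without epimerising C9 or C6 and without touching the allylic bromide.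

Step 17
Reactants: 20 methyl (2E,6E)-2-[(1S)-1-acetoxy-2-oxoethyl]-7-[(2R)-4-(bromomethyl)-5-oxo-2,5-dihydrofuran-2-yl]-6-methylhepta-2,6-dienoate
Product: 22 methyl (6R,7R,8R,9S)-9-acetoxy-8-hydroxygermacra-1(10)E,4E,11(13)-trien-12,6-olid-14-oate (8α-OH cis to 9α-OAc; trans-fused lactone), via allylchromium dichloride 21 (not isolated)
Conditions: CrCl2 (10 equiv), THF, 25 °C, syringe-pump addition of 20 over 12 h (final 2 mM); H2O quench
Reagents that add atoms: none
Why: Two equivalents of CrCl2 reduce the allylic C13–Br bond to the allylchromium 21, whose γ-carbon C7 adds to the tethered C8 aldehyde through a closed six-membered chair transition state with transposition of the double bond to C11=C13 (intramolecular Nozaki–Hiyama–Kishi allylation; closest precedents are chromium-mediated cyclisations of 2-(bromomethyl)acrylate aldehydes to germacranolides and intermolecular additions of 3-(bromomethyl)furan-2(5H)-one to aldehydes). The ten-membered carbocycle closes in a 10-exo-trig mode, while the γ-lactone is already present and only gains its exocyclic methylene. C7 is controlled by C6: the aldehyde must reach the butenolide face opposite to the C6–C5 bond, because the syn approach would force a nearly eclipsed C5–C6–C7–C8 torsion in the forming ring, and this gives the trans-fused lactone (H-6β, H-7α). C8 is controlled twice in the same sense: the ring-locked E-type allylchromium (C6 trans to the CH2–Cr carbon) with C9 equatorial in the chair places H-7 and H-8 antiperiplanar (7,8-anti), and polar Felkin–Anh addition anti to the C9–OAc bond gives the 8,9-anti relationship, both leading to the 8α-alcohol 22 in a product-like ring conformation (C9 anti to C11), which is the C8 epimer of the target oxygen pattern and is inverted by design in step 20. The step needs γ- over α-attack of the allyl unit (secured by the cyclic transition state of allylchromium reagents), aldehyde over ester chemoselectivity (inherent to organochromium reagents, which also leave the acetate and the enoate untouched) and intra- over intermolecular coupling (secured by slow addition at high dilution).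

Step 18
Reactants: 23 methyl 2-(hydroxymethyl)acrylate
Product: 24 methyl 2-[(tert-butyldimethylsilyloxy)methyl]acrylate
Conditions: TBSCl, imidazole, CH2Cl2, 0 °C → rt
Reagents that add atoms: tert-butyldimethylsilyl chloride CC(C)(C)[Si](C)(C)Cl
Why: Standard silylation masks the primary alcohol, which would otherwise compete as a Mitsunobu substrate in step 20.

Step 19
Reactants: 24 methyl 2-[(tert-butyldimethylsilyloxy)methyl]acrylate
Product: 25 2-[(tert-butyldimethylsilyloxy)methyl]acrylic acid
Conditions: LiOH, THF/H2O, 0 °C; then 0.5 M HCl to pH 4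
Reagents that add atoms: lithium hydroxide [Li+].[OH-]
Why: Saponification of the methyl ester at 0 °C is faster than conjugate addition of hydroxide, and the primary silyl ether survives the brief cold acidification.

Step 20
Reactants: 22 methyl (6R,7R,8R,9S)-9-acetoxy-8-hydroxygermacra-1(10)E,4E,11(13)-trien-12,6-olid-14-oate; 25 2-[(tert-butyldimethylsilyloxy)methyl]acrylic acid
Product: 26 methyl (6R,7S,8S,9S)-9-acetoxy-8-{2-[(tert-butyldimethylsilyloxy)methyl]acryloyloxy}germacra-1(10)E,4E,11(13)-trien-12,6-olid-14-oate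
Conditions: PPh3, diisopropyl azodicarboxylate, toluene, 0 °C → rt (betaine pre-formed)
Reagents that add atoms: none
Why: Mitsunobu esterification: the C8 hydroxyl is activated as the oxyphosphonium ion and displaced by the carboxylate with SN2 inversion, turning the 8α-alcohol into the 8β-ester of the target; the cis C9 acetate cannot participate from the rear, and pre-forming the betaine keeps free phosphine away from the Michael acceptors.

Step 21
Reactants: 26 methyl (6R,7S,8S,9S)-9-acetoxy-8-{2-[(tert-butyldimethylsilyloxy)methyl]acryloyloxy}germacra-1(10)E,4E,11(13)-trien-12,6-olid-14-oate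
Product: 27 methyl (6R,7S,8S,9S)-9-acetoxy-8-[2-(hydroxymethyl)acryloyloxy]germacra-1(10)E,4E,11(13)-trien-12,6-olid-14-oate (CNP0291058.1)
Conditions: HF·pyridine, pyridine/THF, 0 °C → rt
Reagents that add atoms: none
Why: Fluoride desilylation under buffered conditions should free the primary alcohol without hydrolysing or migrating any of the three esters and without adding to the α-methylene lactone.

**Compound list**

1 | (R)-glycidol | OC[C@@H]1CO1 | starting material
2 | (S)-2-[(4-methoxybenzyloxy)methyl]oxirane | COc1ccc(COC[C@@H]2CO2)cc1 | intermediate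
3 | methyl (S)-3-hydroxy-4-(4-methoxybenzyloxy)butanoate | COC(=O)C[C@H](O)COCc1ccc(OC)cc1 | intermediate
4 | methyl (S)-3-(tert-butyldimethylsilyloxy)-4-(4-methoxybenzyloxy)butanoate | COC(=O)C[C@H](O[Si](C)(C)C(C)(C)C)COCc1ccc(OC)cc1 | intermediate
5 | geranyl acetate, (2E)-3,7-dimethylocta-2,6-dien-1-yl acetate | CC(=O)OC/C=C(\C)CCC=C(C)C | starting material
6 | (E)-3-methyl-6-oxohex-2-en-1-yl acetate | CC(=O)OC/C=C(\C)CCC=O | intermediate
7 | methyl (6E)-8-acetoxy-2-[(1S)-1-(tert-butyldimethylsilyloxy)-2-(4-methoxybenzyloxy)ethyl]-3-hydroxy-6-methyloct-6-enoate, mixture at C2 and C3 | CC(=O)OC/C=C(\C)CCC(O)C(C(=O)OC)[C@H](O[Si](C)(C)C(C)(C)C)COCc1ccc(OC)cc1 | intermediate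
8 | 3-O-methanesulfonate of 7 (mesylate, not isolated) | CC(=O)OC/C=C(\C)CCC(OS(C)(=O)=O)C(C(=O)OC)[C@H](O[Si](C)(C)C(C)(C)C)COCc1ccc(OC)cc1 | intermediate
9 | methyl (2E,6E)-8-acetoxy-2-[(1S)-1-(tert-butyldimethylsilyloxy)-2-(4-methoxybenzyloxy)ethyl]-6-methylocta-2,6-dienoate | CC(=O)OC/C=C(\C)CC/C=C(/C(=O)OC)[C@H](O[Si](C)(C)C(C)(C)C)COCc1ccc(OC)cc1 | intermediate
10 | methyl (2E,6E)-2-[(1S)-1-(tert-butyldimethylsilyloxy)-2-(4-methoxybenzyloxy)ethyl]-8-hydroxy-6-methylocta-2,6-dienoate | OC/C=C(\C)CC/C=C(/C(=O)OC)[C@H](O[Si](C)(C)C(C)(C)C)COCc1ccc(OC)cc1 | intermediate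
11 | methyl (2E,6E)-2-[(1S)-1-(tert-butyldimethylsilyloxy)-2-(4-methoxybenzyloxy)ethyl]-6-methyl-8-oxoocta-2,6-dienoate | O=C/C=C(\C)CC/C=C(/C(=O)OC)[C@H](O[Si](C)(C)C(C)(C)C)COCc1ccc(OC)cc1 | intermediate
12 | methyl (2E,6E)-2-[(1S)-1-hydroxy-2-(4-methoxybenzyloxy)ethyl]-6-methyl-8-oxoocta-2,6-dienoate | O=C/C=C(\C)CC/C=C(/C(=O)OC)[C@H](O)COCc1ccc(OC)cc1 | intermediate
13 | methyl (2E,6E)-2-[(1S)-1-acetoxy-2-(4-methoxybenzyloxy)ethyl]-6-methyl-8-oxoocta-2,6-dienoate | O=C/C=C(\C)CC/C=C(/C(=O)OC)[C@H](OC(C)=O)COCc1ccc(OC)cc1 | intermediate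
14 | methyl (2E,6E)-2-[(1S)-1-acetoxy-2-(4-methoxybenzyloxy)ethyl]-8-hydroxy-6-methyldeca-2,6,9-trienoate, both C8 epimers (future C6) | C=CC(O)/C=C(\C)CC/C=C(/C(=O)OC)[C@H](OC(C)=O)COCc1ccc(OC)cc1 | intermediate
15 | methyl (2E,6E,8S)-2-[(1S)-1-acetoxy-2-(4-methoxybenzyloxy)ethyl]-8-hydroxy-6-methyldeca-2,6,9-trienoate | C=C[C@H](O)/C=C(\C)CC/C=C(/C(=O)OC)[C@H](OC(C)=O)COCc1ccc(OC)cc1 | intermediate
16 | 2-(bromomethyl)acrylic acid | C=C(CBr)C(=O)O | starting material
17 | methyl (2E,6E,8S)-2-[(1S)-1-acetoxy-2-(4-methoxybenzyloxy)ethyl]-8-[2-(bromomethyl)acryloyloxy]-6-methyldeca-2,6,9-trienoate | C=C[C@H](OC(=O)C(=C)CBr)/C=C(\C)CC/C=C(/C(=O)OC)[C@H](OC(C)=O)COCc1ccc(OC)cc1 | intermediate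
18 | methyl (2E,6E)-2-[(1S)-1-acetoxy-2-(4-methoxybenzyloxy)ethyl]-7-[(2R)-4-(bromomethyl)-5-oxo-2,5-dihydrofuran-2-yl]-6-methylhepta-2,6-dienoate | O=C1O[C@@H](C=C1CBr)/C=C(\C)CC/C=C(/C(=O)OC)[C@H](OC(C)=O)COCc2ccc(OC)cc2 | intermediate
19 | methyl (2E,6E)-2-[(1S)-1-acetoxy-2-hydroxyethyl]-7-[(2R)-4-(bromomethyl)-5-oxo-2,5-dihydrofuran-2-yl]-6-methylhepta-2,6-dienoate | O=C1O[C@@H](C=C1CBr)/C=C(\C)CC/C=C(/C(=O)OC)[C@H](OC(C)=O)CO | intermediate
20 | methyl (2E,6E)-2-[(1S)-1-acetoxy-2-oxoethyl]-7-[(2R)-4-(bromomethyl)-5-oxo-2,5-dihydrofuran-2-yl]-6-methylhepta-2,6-dienoate | O=C1O[C@@H](C=C1CBr)/C=C(\C)CC/C=C(/C(=O)OC)[C@H](OC(C)=O)C=O | intermediate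
21 | allylchromium dichloride derived from 20 (CrCl2 in place of Br at C13; trivalent chromium; not isolated) | O=C1O[C@@H](C=C1C[Cr](Cl)Cl)/C=C(\C)CC/C=C(/C(=O)OC)[C@H](OC(C)=O)C=O | intermediate
22 | methyl (6R,7R,8R,9S)-9-acetoxy-8-hydroxygermacra-1(10)E,4E,11(13)-trien-12,6-olid-14-oate (8α-OH, 9α-OAc, H-6β, H-7α) | O[C@@H]1[C@H]2C(=C)C(=O)O[C@@H]2/C=C(\C)CC/C=C(/C(=O)OC)[C@@H]1OC(C)=O | intermediate
23 | methyl 2-(hydroxymethyl)acrylate | C=C(CO)C(=O)OC | starting material
24 | methyl 2-[(tert-butyldimethylsilyloxy)methyl]acrylate | C=C(CO[Si](C)(C)C(C)(C)C)C(=O)OC | intermediate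
25 | 2-[(tert-butyldimethylsilyloxy)methyl]acrylic acid | C=C(CO[Si](C)(C)C(C)(C)C)C(=O)O | intermediate
26 | methyl (6R,7S,8S,9S)-9-acetoxy-8-{2-[(tert-butyldimethylsilyloxy)methyl]acryloyloxy}germacra-1(10)E,4E,11(13)-trien-12,6-olid-14-oate | C=C(CO[Si](C)(C)C(C)(C)C)C(=O)O[C@H]1[C@H]2C(=C)C(=O)O[C@@H]2/C=C(\C)CC/C=C(/C(=O)OC)[C@@H]1OC(C)=O | intermediate
27 | methyl (6R,7S,8S,9S)-9-acetoxy-8-[2-(hydroxymethyl)acryloyloxy]germacra-1(10)E,4E,11(13)-trien-12,6-olid-14-oate (CNP0291058.1) | C=C(CO)C(=O)O[C@H]1[C@H]2C(=C)C(=O)O[C@@H]2/C=C(\C)CC/C=C(/C(=O)OC)[C@@H]1OC(C)=O | target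

**Step count and risks**

Total step count: 21. Longest linear sequence: 18 steps (steps 1–3, 5–17, 20, 21).

Steps most likely to fail:

Step 17 (macrocyclisation). The allylchromium may couple intermolecularly or be protonated before it reaches the aldehyde, and facial control at the aldehyde may be lower than predicted. Fallback: setting out from 19, stannylation of the allylic bromide with Bu3SnSnBu3 and Pd(PPh3)4 would give the allylstannane alcohol F1, and Dess–Martin oxidation the stannyl aldehyde F2. BF3·OEt2 in dilute CH2Cl2 at −78 °C would then close the ring by an open-transition-state allylstannane addition, which needs no reducing metal. Felkin–Anh control and the same ring-conformational preference are expected to lead again to alcohol 22, where the route is rejoined.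

Step 20 (Mitsunobu inversion). The hindered C8 oxyphosphonium ion may eliminate, or may not be displaced at a carbon flanked by two substituted centres. Fallback: setting out from 22, buffered Dess–Martin oxidation would give the C8 ketone F3. Luche reduction (NaBH4, CeCl3·7H2O, MeOH, −78 °C) from the less hindered α-face, opposite the β-oriented lactone carbon C11, would give the 8β-alcohol F4. Steglich acylation of F4 with acid 25 (retention) would return to 26.

Step 14 (ring-closing metathesis). The catalyst may be deactivated by the allylic bromide, or ruthenium hydrides may cause double-bond migration before ring closure. Fallback: setting out from 15, Steglich esterification with acid 25 would give the silyloxymethyl acrylate F5, and ring-closing metathesis the silyloxymethyl butenolide F6. HF·pyridine would give the hydroxymethyl butenolide F7, and Appel bromination (CBr4, PPh3, CH2Cl2, 0 °C) would return to 18.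

Further compounds
F1 | step 17 | methyl (2E,6E)-2-[(1S)-1-acetoxy-2-hydroxyethyl]-6-methyl-7-[(2R)-5-oxo-4-(tributylstannylmethyl)-2,5-dihydrofuran-2-yl]hepta-2,6-dienoate | O=C1O[C@@H](C=C1C[Sn](CCCC)(CCCC)CCCC)/C=C(\C)CC/C=C(/C(=O)OC)[C@H](OC(C)=O)CO
F2 | step 17 | methyl (2E,6E)-2-[(1S)-1-acetoxy-2-oxoethyl]-6-methyl-7-[(2R)-5-oxo-4-(tributylstannylmethyl)-2,5-dihydrofuran-2-yl]hepta-2,6-dienoate | O=C1O[C@@H](C=C1C[Sn](CCCC)(CCCC)CCCC)/C=C(\C)CC/C=C(/C(=O)OC)[C@H](OC(C)=O)C=O
F3 | step 20 | methyl 9α-acetoxy-8-oxogermacra-1(10)E,4E,11(13)-trien-12,6-olid-14-oate | O=C1[C@H]2C(=C)C(=O)O[C@@H]2/C=C(\C)CC/C=C(/C(=O)OC)[C@@H]1OC(C)=O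
F4 | step 20 | methyl 9α-acetoxy-8β-hydroxygermacra-1(10)E,4E,11(13)-trien-12,6-olid-14-oate | O[C@H]1[C@H]2C(=C)C(=O)O[C@@H]2/C=C(\C)CC/C=C(/C(=O)OC)[C@@H]1OC(C)=O
F5 | step 14 | methyl (2E,6E,8S)-2-[(1S)-1-acetoxy-2-(4-methoxybenzyloxy)ethyl]-8-{2-[(tert-butyldimethylsilyloxy)methyl]acryloyloxy}-6-methyldeca-2,6,9-trienoate | C=C[C@H](OC(=O)C(=C)CO[Si](C)(C)C(C)(C)C)/C=C(\C)CC/C=C(/C(=O)OC)[C@H](OC(C)=O)COCc1ccc(OC)cc1
F6 | step 14 | methyl (2E,6E)-2-[(1S)-1-acetoxy-2-(4-methoxybenzyloxy)ethyl]-7-[(2R)-4-[(tert-butyldimethylsilyloxy)methyl]-5-oxo-2,5-dihydrofuran-2-yl]-6-methylhepta-2,6-dienoate | O=C1O[C@@H](C=C1CO[Si](C)(C)C(C)(C)C)/C=C(\C)CC/C=C(/C(=O)OC)[C@H](OC(C)=O)COCc2ccc(OC)cc2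
F7 | step 14 | methyl (2E,6E)-2-[(1S)-1-acetoxy-2-(4-methoxybenzyloxy)ethyl]-7-[(2R)-4-(hydroxymethyl)-5-oxo-2,5-dihydrofuran-2-yl]-6-methylhepta-2,6-dienoate | O=C1O[C@@H](C=C1CO)/C=C(\C)CC/C=C(/C(=O)OC)[C@H](OC(C)=O)COCc2ccc(OC)cc2
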